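## Retrosynthetic overview

1. The free 4-hydroxy-2-pyranone on C3 is made last: its ring comes from a dioxinone (acylketene cyclisation), attached by a vinylogous Mukaiyama aldol to a C3-aldehyde, followed by global desilylation.
2. The trans-dihydrofuran is closed just before that, by acid-mediated 5-exo capture of the benzylic cation (C2) by the 4-OH of the styrylpyranone; C3 is already fixed and dictates trans.
3. Key C2–C3 bond: Evans syn-aldol between an N-(pyranon-3-ylacetyl)oxazolidinone and 3,4-bis(silyloxy)benzaldehyde; this sets C3 absolutely.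
4. The imide comes from O-silyl bisnoryangonin by reductive alkylation at C3 with glyoxylic acid; the styrylpyranone comes from p-coumaroyl chloride and a dioxinone dienolate (Claisen, then thermolysis).
5. Ring order: styryl-2-pyranone (first), dihydrofuran, 4-hydroxy-2-pyranone (last).

Assumptions and abbreviations: glyoxylic acid is bought as its monohydrate and drawn as the free aldehyde; TBS = tert-butyldimethylsilyl, MOM = methoxymethyl; styrylpyranones are handled in amber glassware. The route is a paper design and has not been run.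

## Route

Step 1
Reactants: 1 (E)-3-(4-hydroxyphenyl)prop-2-enoic acid (p-coumaric acid)
Product: 3 (E)-3-[4-(TBSO)phenyl]prop-2-enoic acid, via bis-silylated TBS ester 2 (not isolated)
Conditions: TBSCl (2.3 eq), imidazole (5 eq), DMF, rt; then K2CO3, THF/MeOH/H2O, 0 °C, 30 min; pH 4 work-up
Reagents that add atoms: TBSCl, CC(C)(C)[Si](C)(C)Cl
Why: Silylation of both OH groups followed by selective hydrolysis of the much more labile silyl ester leaves only the aryl silyl ether (protection and selective deprotection).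

Step 2
Reactants: 3 (E)-3-[4-(TBSO)phenyl]prop-2-enoic acid; 4 2,2,6-trimethyl-4H-1,3-dioxin-4-one
Product: 7 6-[(3E)-4-[4-(TBSO)phenyl]-2-oxobut-3-en-1-yl]-2,2-dimethyl-4H-1,3-dioxin-4-one, via lithium dienolate 5 (not isolated), via acid chloride 6 (not isolated)
Conditions: (a) 3, (COCl)2, cat. DMF, CH2Cl2, 0 °C to rt, evaporate; (b) 4 (2.2 eq), LiHMDS (2.2 eq), THF, −78 °C, then 6, −78 to −40 °C; AcOH quench
Reagents that add atoms: none
Why: The γ-lithiated dioxinone is C-acylated at its terminal carbon by the acid chloride in a vinylogous Claisen condensation, the second equivalent of enolate covering the more acidic product.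

Step 3
Reactants: 7 6-[(3E)-4-[4-(TBSO)phenyl]-2-oxobut-3-en-1-yl]-2,2-dimethyl-4H-1,3-dioxin-4-one
Product: 9 4-hydroxy-6-[(E)-2-[4-(TBSO)phenyl]ethenyl]-2H-pyran-2-one, via acylketene 8 (not isolated)
Conditions: toluene, 110 °C, 1 h
Reagents that add atoms: none
Why: Thermal retro-[4+2] of the dioxinone expels acetone to give an acylketene that is trapped by the enol oxygen of the δ-ketone, forming the 4-hydroxy-2-pyranone (dioxinone thermolysis).

Step 4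
Reactants: 9 4-hydroxy-6-[(E)-2-[4-(TBSO)phenyl]ethenyl]-2H-pyran-2-one; 10 glyoxylic acid
Product: 12 2-[4-hydroxy-2-oxo-6-[(E)-2-[4-(TBSO)phenyl]ethenyl]-2H-pyran-3-yl]acetic acid, via alkylidene pyrandione 11 (not isolated)
Conditions: glyoxylic acid monohydrate (1.2 eq), Hantzsch ester (diethyl 1,4-dihydro-2,6-dimethylpyridine-3,5-dicarboxylate, 1.3 eq), L-proline (20 mol%), EtOH/CH2Cl2, rt
Reagents that add atoms: none
Why: Knoevenagel condensation at C3, the only nucleophilic carbon of the vinylogous acid, gives an alkylidene that Hantzsch ester reduces in situ before a second pyranone can add (organocatalytic reductive alkylation).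

Step 5
Reactants: 12 2-[4-hydroxy-2-oxo-6-[(E)-2-[4-(TBSO)phenyl]ethenyl]-2H-pyran-3-yl]acetic acid
Product: 13 prop-2-en-1-yl 2-[4-hydroxy-2-oxo-6-[(E)-2-[4-(TBSO)phenyl]ethenyl]-2H-pyran-3-yl]acetate
Conditions: allyl bromide (1.05 eq), KHCO3 (1.1 eq), DMF, 0 °C to rt
Reagents that add atoms: allyl bromide, C=CCBr
Why: With one equivalent of bicarbonate the carboxylate (pKa about 4) is formed and SN2-alkylated in preference to the delocalised pyranone OH (carboxylate O-alkylation).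

Step 6
Reactants: 13 prop-2-en-1-yl 2-[4-hydroxy-2-oxo-6-[(E)-2-[4-(TBSO)phenyl]ethenyl]-2H-pyran-3-yl]acetate
Product: 14 prop-2-en-1-yl 2-[4-(MOMO)-2-oxo-6-[(E)-2-[4-(TBSO)phenyl]ethenyl]-2H-pyran-3-yl]acetate
Conditions: MOMCl (1.5 eq), i-Pr2NEt (2 eq), CH2Cl2, 0 °C to rt
Reagents that add atoms: chloromethyl methyl ether, COCCl
Why: Amine-mediated O-alkylation of the acidic 4-OH gives a vinylogous MOM ester that survives Pd(0), boron enolisation, hydride and oxidation but is removed by acid (MOM protection).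

Step 7
Reactants: 14 prop-2-en-1-yl 2-[4-(MOMO)-2-oxo-6-[(E)-2-[4-(TBSO)phenyl]ethenyl]-2H-pyran-3-yl]acetate
Product: 15 2-[4-(MOMO)-2-oxo-6-[(E)-2-[4-(TBSO)phenyl]ethenyl]-2H-pyran-3-yl]acetic acid
Conditions: Pd(PPh3)4 (5 mol%), morpholine (1.5 eq), THF, 0 °C to rt; dilute citric acid wash
Reagents that add atoms: none
Why: Pd(0)-catalysed allyl transfer to morpholine (Tsuji–Trost deallylation) frees the acid under neutral conditions that leave MOM, TBS and the pyranone untouched.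

Step 8
Reactants: 15 2-[4-(MOMO)-2-oxo-6-[(E)-2-[4-(TBSO)phenyl]ethenyl]-2H-pyran-3-yl]acetic acid; 16 (4S)-4-benzyl-1,3-oxazolidin-2-one
Product: 18 (4S)-4-benzyl-3-[2-[4-(MOMO)-2-oxo-6-[(E)-2-[4-(TBSO)phenyl]ethenyl]-2H-pyran-3-yl]acetyl]-1,3-oxazolidin-2-one, via mixed pivalic anhydride 17 (not isolated)
Conditions: PivCl (1.1 eq), Et3N (2.5 eq), THF, −20 °C; then 16 (1.0 eq), LiCl (1.1 eq), rt
Reagents that add atoms: none
Why: Mixed-anhydride activation and LiCl-assisted N-acylation of the oxazolidinone at the less hindered carbonyl give the imide without strong base (auxiliary N-acylation).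

Step 9
Reactants: 19 3,4-dihydroxybenzaldehyde
Product: 20 3,4-bis(TBSO)benzaldehyde
Conditions: TBSCl (2.4 eq), imidazole (5 eq), DMF, rt
Reagents that add atoms: TBSCl, CC(C)(C)[Si](C)(C)Cl
Why: Imidazole-promoted silylation of both phenols (silyl ether protection).

Step 10
Reactants: 18 (4S)-4-benzyl-3-[2-[4-(MOMO)-2-oxo-6-[(E)-2-[4-(TBSO)phenyl]ethenyl]-2H-pyran-3-yl]acetyl]-1,3-oxazolidin-2-one; 20 3,4-bis(TBSO)benzaldehyde
Product: 22 (4S)-4-benzyl-3-[(2S,3S)-3-[3,4-bis(TBSO)phenyl]-3-hydroxy-2-[4-(MOMO)-2-oxo-6-[(E)-2-[4-(TBSO)phenyl]ethenyl]-2H-pyran-3-yl]propanoyl]-1,3-oxazolidin-2-one, via Z-boron enolate 21 (not isolated)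
Conditions: n-Bu2BOTf (1.3 eq), i-Pr2NEt (1.5 eq), CH2Cl2, −78 to 0 °C; 20 (1.3 eq), −78 to 0 °C; pH 7 buffer, MeOH, 30% H2O2, 0 °C
Reagents that add atoms: none
Why: Evans boron aldol: the Z-enolate reacts through a Zimmerman–Traxler chair on the face away from the benzyl group of the dipole-minimised (S)-auxiliary, setting the α-centre (future C3, S) and the 2,3-syn carbinol (future C2, S).

Step 11
Reactants: 22 the syn-aldol adduct
Product: 23 (4S)-4-benzyl-3-[(2S,3S)-3-[3,4-bis(TBSO)phenyl]-3-(TBSO)-2-[4-(MOMO)-2-oxo-6-[(E)-2-[4-(TBSO)phenyl]ethenyl]-2H-pyran-3-yl]propanoyl]-1,3-oxazolidin-2-one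
Conditions: TBSOTf (1.5 eq), 2,6-lutidine (3 eq), CH2Cl2, −78 to −20 °C
Reagents that add atoms: TBSOTf, CC(C)(C)[Si](C)(C)OS(=O)(=O)C(F)(F)F
Why: Silyl triflate silylation of the hindered benzylic alcohol blocks retro-aldol and β-elimination and distinguishes it from the primary alcohol made next (silyl ether protection).

Step 12
Reactants: 23 the O-TBS aldol imide
Product: 24 (2R,3S)-3-[3,4-bis(TBSO)phenyl]-3-(TBSO)-2-[4-(MOMO)-2-oxo-6-[(E)-2-[4-(TBSO)phenyl]ethenyl]-2H-pyran-3-yl]propan-1-ol (CIP label at C2 changes, geometry unchanged)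
Conditions: LiBH4 (2 eq), MeOH (2 eq), THF, −10 to 0 °C, monitored closely
Reagents that add atoms: none
Why: The chelation-activated N-acyl oxazolidinone is reduced faster than the vinylogous pyranone lactone, releasing the auxiliary without touching the α-centre (reductive auxiliary cleavage).

Step 13
Reactants: 24 the primary alcohol
Product: 25 (2S,3S)-3-[3,4-bis(TBSO)phenyl]-3-(TBSO)-2-[4-(MOMO)-2-oxo-6-[(E)-2-[4-(TBSO)phenyl]ethenyl]-2H-pyran-3-yl]propanal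
Conditions: Dess–Martin periodinane (1.3 eq), NaHCO3, CH2Cl2, 0 °C to rt; used crude at once
Reagents that add atoms: none
Why: Dess–Martin oxidation under buffered non-basic conditions gives the α-branched aldehyde without epimerisation, and the β-silyloxy group is a poor leaving group.

Step 14
Reactants: 4 2,2,6-trimethyl-4H-1,3-dioxin-4-one
Product: 27 [(2,2-dimethyl-6-methylidene-6H-1,3-dioxin-4-yl)oxy]trimethylsilane, via sodium dienolate 26 (not isolated)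
Conditions: NaHMDS (1.05 eq), THF, −78 °C, 30 min; TMSCl (1.2 eq), −78 °C to rt; pentane, filter under argon, distil under reduced pressure
Reagents that add atoms: chlorotrimethylsilane, C[Si](C)(C)Cl
Why: Kinetic γ-deprotonation of the dioxinone by the hindered sodium amide and O-silylation of the resulting dienolate by TMSCl give the silyl dienol ether (vinylogous silyl ketene acetal formation).

Step 15
Reactants: 25 the aldehyde; 27 the silyl dienol ether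
Product: 28 6-[(2RS,3R,4S)-4-[3,4-bis(TBSO)phenyl]-2-hydroxy-4-(TBSO)-3-[4-(MOMO)-2-oxo-6-[(E)-2-[4-(TBSO)phenyl]ethenyl]-2H-pyran-3-yl]butyl]-2,2-dimethyl-4H-1,3-dioxin-4-one (mixture at the new carbinol)
Conditions: 27 (2.5 eq), BF3·OEt2 (1.5 eq), CH2Cl2, −78 °C; NaHCO3 quench at −78 °C
Reagents that add atoms: none
Why: BF3-promoted vinylogous Mukaiyama aldol addition through the γ-carbon of the dienol ether joins the last four carbons under non-basic conditions that preserve the α-centre; the new carbinol centre is removed in the next step.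

Step 16
Reactants: 28 the δ-hydroxy dioxinone
Product: 29 6-[(3S,4S)-4-[3,4-bis(TBSO)phenyl]-2-oxo-4-(TBSO)-3-[4-(MOMO)-2-oxo-6-[(E)-2-[4-(TBSO)phenyl]ethenyl]-2H-pyran-3-yl]butyl]-2,2-dimethyl-4H-1,3-dioxin-4-one
Conditions: Dess–Martin periodinane (1.5 eq), NaHCO3, CH2Cl2, 0 °C to rt
Reagents that add atoms: none
Why: Dess–Martin oxidation gives the β-keto-dioxinone and removes the γ-hydroxyl that could trigger retro-Prins fragmentation in the acid step.

Step 17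
Reactants: 29 the acyclic β-keto-dioxinone
Product: 31 6-[2-[(2S,3S)-2-[3,4-bis(TBSO)phenyl]-4-oxo-6-[(E)-2-[4-(TBSO)phenyl]ethenyl]-2,3-dihydro-4H-furo[3,2-c]pyran-3-yl]-2-oxoethyl]-2,2-dimethyl-4H-1,3-dioxin-4-one (2,3-trans), via 4-hydroxypyranone 30 (not isolated)
Conditions: TFA/CH2Cl2 (1:10), 0.01 M, 0 °C, 30–60 min; NaHCO3 quench
Reagents that add atoms: none
Why: TFA cleaves the vinylogous MOM ester and ionises the p-silyloxybenzylic silyl ether, and reversible 5-exo capture of the cation by the pyranone 4-OH (SN1 cycloetherification) gives the thermodynamic 2,3-trans dihydrofuran, so C2 (S) is dictated by the fixed C3.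

Step 18
Reactants: 31 the cyclised β-keto-dioxinone
Product: 33 (2S,3S)-2-[3,4-bis(TBSO)phenyl]-3-(4-hydroxy-2-oxo-2H-pyran-6-yl)-6-[(E)-2-[4-(TBSO)phenyl]ethenyl]-2,3-dihydro-4H-furo[3,2-c]pyran-4-one, via acylketene 32 (not isolated)
Conditions: toluene, 110 °C, 45 min
Reagents that add atoms: none
Why: Retro-[4+2] loss of acetone gives an acylketene that is trapped by the enol oxygen of the adjacent ketone, forming the second 4-hydroxy-2-pyranone under neutral conditions (dioxinone thermolysis).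

Step 19
Reactants: 33 the tris-TBS ether
Product: 34 (2S,3S)-2-(3,4-dihydroxyphenyl)-3-(4-hydroxy-2-oxo-2H-pyran-6-yl)-6-[(E)-2-(4-hydroxyphenyl)ethenyl]-2,3-dihydro-4H-furo[3,2-c]pyran-4-one (target)
Conditions: HF·pyridine, THF/pyridine, 0 °C to rt; pH 4 work-up, Sephadex LH-20 or RP-HPLC under argon
Reagents that add atoms: none
Why: Fluoride cleaves the three aryl silyl ethers under mildly acidic conditions that avoid base-induced air oxidation of the catechol and leave both stereocentres untouched (global desilylation).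

## Compound list

1 | (E)-3-(4-hydroxyphenyl)prop-2-enoic acid | OC(=O)/C=C/c1ccc(O)cc1 | starting material
2 | TBS (E)-3-[4-(TBSO)phenyl]prop-2-enoate | CC(C)(C)[Si](C)(C)OC(=O)/C=C/c1ccc(O[Si](C)(C)C(C)(C)C)cc1 | intermediate
3 | (E)-3-[4-(TBSO)phenyl]prop-2-enoic acid | OC(=O)/C=C/c1ccc(O[Si](C)(C)C(C)(C)C)cc1 | intermediate
4 | 2,2,6-trimethyl-4H-1,3-dioxin-4-one | CC1=CC(=O)OC(C)(C)O1 | starting material
5 | lithium 2,2-dimethyl-6-methylidene-6H-1,3-dioxin-4-olate | [Li+].C=C1C=C([O-])OC(C)(C)O1 | intermediate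
6 | (E)-3-[4-(TBSO)phenyl]prop-2-enoyl chloride | ClC(=O)/C=C/c1ccc(O[Si](C)(C)C(C)(C)C)cc1 | intermediate
7 | 6-[(3E)-4-[4-(TBSO)phenyl]-2-oxobut-3-en-1-yl]-2,2-dimethyl-4H-1,3-dioxin-4-one | CC1(C)OC(=O)C=C(CC(=O)/C=C/c2ccc(O[Si](C)(C)C(C)(C)C)cc2)O1 | intermediate
8 | (6E)-7-[4-(TBSO)phenyl]hepta-1,6-diene-1,3,5-trione (acylketene) | O=C=CC(=O)CC(=O)/C=C/c1ccc(O[Si](C)(C)C(C)(C)C)cc1 | intermediate
9 | 4-hydroxy-6-[(E)-2-[4-(TBSO)phenyl]ethenyl]-2H-pyran-2-one | O=c1cc(O)cc(/C=C/c2ccc(O[Si](C)(C)C(C)(C)C)cc2)o1 | intermediate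
10 | glyoxylic acid | O=CC(=O)O | starting material
11 | 2-[2,4-dioxo-6-[(E)-2-[4-(TBSO)phenyl]ethenyl]-2H-pyran-3(4H)-ylidene]acetic acid | OC(=O)C=C1C(=O)C=C(/C=C/c2ccc(O[Si](C)(C)C(C)(C)C)cc2)OC1=O | intermediate
12 | 2-[4-hydroxy-2-oxo-6-[(E)-2-[4-(TBSO)phenyl]ethenyl]-2H-pyran-3-yl]acetic acid | OC(=O)Cc1c(O)cc(/C=C/c2ccc(O[Si](C)(C)C(C)(C)C)cc2)oc1=O | intermediate
13 | allyl ester of 12 | C=CCOC(=O)Cc1c(O)cc(/C=C/c2ccc(O[Si](C)(C)C(C)(C)C)cc2)oc1=O | intermediate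
14 | allyl 2-[4-(MOMO)-2-oxo-6-[(E)-2-[4-(TBSO)phenyl]ethenyl]-2H-pyran-3-yl]acetate | C=CCOC(=O)Cc1c(OCOC)cc(/C=C/c2ccc(O[Si](C)(C)C(C)(C)C)cc2)oc1=O | intermediate
15 | 2-[4-(MOMO)-2-oxo-6-[(E)-2-[4-(TBSO)phenyl]ethenyl]-2H-pyran-3-yl]acetic acid | OC(=O)Cc1c(OCOC)cc(/C=C/c2ccc(O[Si](C)(C)C(C)(C)C)cc2)oc1=O | intermediate
16 | (4S)-4-benzyl-1,3-oxazolidin-2-one | O=C1N[C@@H](Cc2ccccc2)CO1 | starting material
17 | mixed pivalic anhydride of 15 | CC(C)(C)C(=O)OC(=O)Cc1c(OCOC)cc(/C=C/c2ccc(O[Si](C)(C)C(C)(C)C)cc2)oc1=O | intermediate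
18 | (4S)-4-benzyl-3-[2-(pyranon-3-yl)acetyl]oxazolidin-2-one (imide) | O=C(Cc1c(OCOC)cc(/C=C/c2ccc(O[Si](C)(C)C(C)(C)C)cc2)oc1=O)N1[C@@H](Cc2ccccc2)COC1=O | intermediate
19 | 3,4-dihydroxybenzaldehyde | O=Cc1ccc(O)c(O)c1 | starting material
20 | 3,4-bis(TBSO)benzaldehyde | O=Cc1ccc(O[Si](C)(C)C(C)(C)C)c(O[Si](C)(C)C(C)(C)C)c1 | intermediate
21 | (Z)-dibutylboron enolate of 18 | CCCCB(CCCC)O/C(=C\c1c(OCOC)cc(/C=C/c2ccc(O[Si](C)(C)C(C)(C)C)cc2)oc1=O)N1[C@@H](Cc2ccccc2)COC1=O | intermediate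
22 | (2S,3S)-syn-aldol imide | O=C([C@H]([C@H](O)c1ccc(O[Si](C)(C)C(C)(C)C)c(O[Si](C)(C)C(C)(C)C)c1)c1c(OCOC)cc(/C=C/c2ccc(O[Si](C)(C)C(C)(C)C)cc2)oc1=O)N1[C@@H](Cc2ccccc2)COC1=O | intermediate
23 | O-TBS ether of 22 | O=C([C@H]([C@H](O[Si](C)(C)C(C)(C)C)c1ccc(O[Si](C)(C)C(C)(C)C)c(O[Si](C)(C)C(C)(C)C)c1)c1c(OCOC)cc(/C=C/c2ccc(O[Si](C)(C)C(C)(C)C)cc2)oc1=O)N1[C@@H](Cc2ccccc2)COC1=O | intermediate
24 | (2R,3S)-primary alcohol | OC[C@H]([C@H](O[Si](C)(C)C(C)(C)C)c1ccc(O[Si](C)(C)C(C)(C)C)c(O[Si](C)(C)C(C)(C)C)c1)c1c(OCOC)cc(/C=C/c2ccc(O[Si](C)(C)C(C)(C)C)cc2)oc1=O | intermediate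
25 | (2S,3S)-aldehyde | O=C[C@H]([C@H](O[Si](C)(C)C(C)(C)C)c1ccc(O[Si](C)(C)C(C)(C)C)c(O[Si](C)(C)C(C)(C)C)c1)c1c(OCOC)cc(/C=C/c2ccc(O[Si](C)(C)C(C)(C)C)cc2)oc1=O | intermediate
26 | sodium 2,2-dimethyl-6-methylidene-6H-1,3-dioxin-4-olate | [Na+].C=C1C=C([O-])OC(C)(C)O1 | intermediate
27 | [(2,2-dimethyl-6-methylidene-6H-1,3-dioxin-4-yl)oxy]trimethylsilane | C=C1C=C(O[Si](C)(C)C)OC(C)(C)O1 | intermediate
28 | δ-hydroxy dioxinone (carbinol epimers) | CC1(C)OC(=O)C=C(CC(O)[C@H]([C@H](O[Si](C)(C)C(C)(C)C)c2ccc(O[Si](C)(C)C(C)(C)C)c(O[Si](C)(C)C(C)(C)C)c2)c2c(OCOC)cc(/C=C/c3ccc(O[Si](C)(C)C(C)(C)C)cc3)oc2=O)O1 | intermediate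
29 | acyclic (3S,4S)-β-keto-dioxinone | CC1(C)OC(=O)C=C(CC(=O)[C@H]([C@H](O[Si](C)(C)C(C)(C)C)c2ccc(O[Si](C)(C)C(C)(C)C)c(O[Si](C)(C)C(C)(C)C)c2)c2c(OCOC)cc(/C=C/c3ccc(O[Si](C)(C)C(C)(C)C)cc3)oc2=O)O1 | intermediate
30 | de-MOM 4-hydroxypyranone of 29 | CC1(C)OC(=O)C=C(CC(=O)[C@H]([C@H](O[Si](C)(C)C(C)(C)C)c2ccc(O[Si](C)(C)C(C)(C)C)c(O[Si](C)(C)C(C)(C)C)c2)c2c(O)cc(/C=C/c3ccc(O[Si](C)(C)C(C)(C)C)cc3)oc2=O)O1 | intermediate
31 | trans-(2S,3S)-dihydrofuro[3,2-c]pyranone β-keto-dioxinone | CC1(C)OC(=O)C=C(CC(=O)[C@H]2c3c(cc(/C=C/c4ccc(O[Si](C)(C)C(C)(C)C)cc4)oc3=O)O[C@@H]2c2ccc(O[Si](C)(C)C(C)(C)C)c(O[Si](C)(C)C(C)(C)C)c2)O1 | intermediate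
32 | acylketene from 31 | O=C=CC(=O)CC(=O)[C@H]1c2c(cc(/C=C/c3ccc(O[Si](C)(C)C(C)(C)C)cc3)oc2=O)O[C@@H]1c1ccc(O[Si](C)(C)C(C)(C)C)c(O[Si](C)(C)C(C)(C)C)c1 | intermediate
33 | tris-TBS ether of the target | O=c1cc(O)cc([C@H]2c3c(cc(/C=C/c4ccc(O[Si](C)(C)C(C)(C)C)cc4)oc3=O)O[C@@H]2c2ccc(O[Si](C)(C)C(C)(C)C)c(O[Si](C)(C)C(C)(C)C)c2)o1 | intermediate
34 | (2S,3S)-2-(3,4-dihydroxyphenyl)-3-(4-hydroxy-2-oxo-2H-pyran-6-yl)-6-[(E)-2-(4-hydroxyphenyl)ethenyl]-2,3-dihydro-4H-furo[3,2-c]pyran-4-one | O=c1cc(O)cc([C@H]2c3c(cc(/C=C/c4ccc(O)cc4)oc3=O)O[C@@H]2c2ccc(O)c(O)c2)o1 | target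

## Step count and risks

Total steps: 19. Longest linear sequence: 17 (steps 1–8, 10–13, 15–19).

Steps most likely to fail:

Step 10 (aldol of a hindered, Lewis-basic imide with an electron-rich aldehyde; enolisation or conversion may be poor). The fallback sets out from acid 15 and comes back at alcohol 24. Acid 15 is coupled (DCC, DMAP) with (S)-4-benzylthiazolidine-2-thione to give the N-acylthiazolidinethione F1. Its chlorotitanium enolate (TiCl4, i-Pr2NEt, N-methylpyrrolidinone, CH2Cl2, −78 °C) adds to aldehyde 20 in a closed titanium transition state to give the Evans-syn thione aldol F2. TBSOTf/2,6-lutidine gives the silyl ether F3, and NaBH4 in THF/EtOH at 0 °C cleaves the thione auxiliary to alcohol 24.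

Step 12 (hydride may attack the pyranone lactone or the styryl-dienone before the hindered imide is consumed). The fallback sets out from aldol 22 and comes back at aldehyde 25. Transamination of 22 with Me3Al/MeNHOMe·HCl, assisted by the free β-hydroxyl, gives the Weinreb amide F4. TBSOTf/2,6-lutidine gives the silyl ether F5, and Schwartz reagent (Cp2Zr(H)Cl, THF, rt) reduces the amide selectively to aldehyde 25, avoiding the borohydride and the separate oxidation.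

Step 17 (capture by the lactone carbonyl oxygen would give the furo[2,3-b]pyran-4-one isomer; E1 loss of H-3 or MOM-cation alkylation are other possible leaks). The fallback sets out from 29 and comes back at target 34. Thermolysis of 29 (toluene, 110 °C) first forms the second pyranone, giving the acyclic bis-pyranone F6. HF·pyridine removes all four silyl groups to give the MOM-protected pentahydroxy compound F7. Dilute HCl in MeOH at high dilution then removes the MOM group as dimethoxymethane and closes the ring through the p-quinone methide of the free catechol, with oxa-Michael capture by the pyranone 4-OH as in the biogenesis, to give the trans product 34.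

## Further compounds

F1 | step 10 | (4S)-4-benzyl-3-[2-[4-(MOMO)-2-oxo-6-[(E)-2-[4-(TBSO)phenyl]ethenyl]-2H-pyran-3-yl]acetyl]-1,3-thiazolidine-2-thione | O=C(Cc1c(OCOC)cc(/C=C/c2ccc(O[Si](C)(C)C(C)(C)C)cc2)oc1=O)N1[C@@H](Cc2ccccc2)CSC1=S
F2 | step 10 | (2S,3S)-syn-aldol N-acylthiazolidinethione (thione analogue of 22) | O=C([C@H]([C@H](O)c1ccc(O[Si](C)(C)C(C)(C)C)c(O[Si](C)(C)C(C)(C)C)c1)c1c(OCOC)cc(/C=C/c2ccc(O[Si](C)(C)C(C)(C)C)cc2)oc1=O)N1[C@@H](Cc2ccccc2)CSC1=S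
F3 | step 10 | O-TBS ether of F2 | O=C([C@H]([C@H](O[Si](C)(C)C(C)(C)C)c1ccc(O[Si](C)(C)C(C)(C)C)c(O[Si](C)(C)C(C)(C)C)c1)c1c(OCOC)cc(/C=C/c2ccc(O[Si](C)(C)C(C)(C)C)cc2)oc1=O)N1[C@@H](Cc2ccccc2)CSC1=S
F4 | step 12 | (2S,3S)-3-[3,4-bis(TBSO)phenyl]-3-hydroxy-N-methoxy-N-methyl-2-[4-(MOMO)-2-oxo-6-[(E)-2-[4-(TBSO)phenyl]ethenyl]-2H-pyran-3-yl]propanamide | CON(C)C(=O)[C@H]([C@H](O)c1ccc(O[Si](C)(C)C(C)(C)C)c(O[Si](C)(C)C(C)(C)C)c1)c1c(OCOC)cc(/C=C/c2ccc(O[Si](C)(C)C(C)(C)C)cc2)oc1=O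
F5 | step 12 | 3-O-TBS ether of F4 | CON(C)C(=O)[C@H]([C@H](O[Si](C)(C)C(C)(C)C)c1ccc(O[Si](C)(C)C(C)(C)C)c(O[Si](C)(C)C(C)(C)C)c1)c1c(OCOC)cc(/C=C/c2ccc(O[Si](C)(C)C(C)(C)C)cc2)oc1=O
F6 | step 17 | 6-[(1S,2S)-2-[3,4-bis(TBSO)phenyl]-2-(TBSO)-1-[4-(MOMO)-2-oxo-6-[(E)-2-[4-(TBSO)phenyl]ethenyl]-2H-pyran-3-yl]ethyl]-4-hydroxy-2H-pyran-2-one | O=c1cc(O)cc([C@H]([C@H](O[Si](C)(C)C(C)(C)C)c2ccc(O[Si](C)(C)C(C)(C)C)c(O[Si](C)(C)C(C)(C)C)c2)c2c(OCOC)cc(/C=C/c3ccc(O[Si](C)(C)C(C)(C)C)cc3)oc2=O)o1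
F7 | step 17 | 6-[(1S,2S)-2-(3,4-dihydroxyphenyl)-2-hydroxy-1-[6-[(E)-2-(4-hydroxyphenyl)ethenyl]-4-(MOMO)-2-oxo-2H-pyran-3-yl]ethyl]-4-hydroxy-2H-pyran-2-one | O=c1cc(O)cc([C@H]([C@H](O)c2ccc(O)c(O)c2)c2c(OCOC)cc(/C=C/c3ccc(O)cc3)oc2=O)o1
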